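(The earlier runs and the new flask were generated by integration with constants of no real substance.)

Of the constants you want for your quick number, take first the one the oak run hands over, and test your hunch that cold wins against it. The problem stands thus:

| flask | starting material | temperature | remark | time |
|---|---|---|---|---|
| alder | 0.50 M | 0 °C | run made earlier |  |
| oak | 0.75 M | 35 °C | run made earlier |  |
| south-west | 1.0 M | 5 °C |  | 20 d |
| north-east | 1.0 M | 45 °C |  | 20 d |
| south-east | 1.0 M | 65 °C |  | 20 d |
| east | 1.0 M | 25 °C |  | 20 d |

- alder (time / d: target / %, starting material / %): 1.04: 44, 52; 1.67: 57, 44; 2.50: 60, 32; 4.00: 74, 24; 8.00: 86, 16; 12.0: 85, 11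
- oak (time / d: target / %, starting material / %): 0.500: 71, 14; 0.833: 71, 12; 1.25: 66, 7; 1.67: 60, 8; 2.50: 51, 11

(standard deviation of a reading: 2 percentage points)

- percentages count the starting material that a species holds: one target or isomer of the product or crystals counts as two
- target is meant together with its crystals
- solid, in amounts per volume of the solution: crystals
- the earlier runs were read with a standard deviation of 2 percentage points
- steps that have been proposed: 2 starting material <-> target; target <-> isomer of the product; starting material <-> dormant form; crystals <-> target

* the best flask by amount of target, in percent of the starting material charged; "all alike" if 1.5 percentage points covers them all (south-west / north-east / south-east / east / all alike)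
* amount of target at the end, in percent of the starting material charged, south-west
* amount of target at the end, in percent of the starting material charged, north-east
* amount of target at the end, in percent of the starting material charged, south-east
* amount of target at the end, in percent of the starting material charged, east

In oak the target falls from 71% at 0.833 d to 51% at 2.50 d, and the readings between lie on that straight line within the 2 percentage points scatter. Count that fall in molar target, halving the percentage since one target counts as two:

drain = 20 points × 0.75 M / 2 / 1.67 d = 0.0450 M d⁻¹

Call this the drain: the target lost per day per litre while crystals hold c(target) at a fixed level, a zero-order loss in the usual term, so it does not scale with the charge. Assume, as my own guess, a factor of 3 for the 10 degrees down to east, and run that drain from alder's 86% over 20 d: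

east estimate = 86% − 2 × 0.0150 M d⁻¹ × 20 d / 1.0 M = 26.0%

Treat this as a rough figure, since the factor is a guess and the drain is read off scattered readings. Carry the same guessed factor on down to south-west and the drain comes to 0.00167 M d⁻¹, less than at east, so pick south-west.

The forecast, on its own grounds (“The fate of the target then decides everything”), says south-west, with 86%, 13%, 9% and 25% for south-west, north-east, south-east and east. My estimate for east stands near its figure, though by a different reckoning.

The flasks give 92.3%, 10.8%, 13.4% and 51.0% in that order, so south-west is best.

    2 starting material ⇌ target (K = 15.0 M⁻¹, k = 1.23 × 10⁻⁴ M⁻¹ s⁻¹, Ea = 70.0 kJ mol⁻¹, ΔH = −35.0 kJ mol⁻¹)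
    target ⇌ isomer of the product (K = 4.80, k = 2.78 × 10⁻⁶ s⁻¹, Ea = 98.0 kJ mol⁻¹, ΔH = −22.0 kJ mol⁻¹)
    starting material ⇌ dormant form (K = 8.70, k = 7.06 × 10⁻⁷ s⁻¹, Ea = 107 kJ mol⁻¹, ΔH = −18.0 kJ mol⁻¹)
    crystals ⇌ target, rate k4*(cs4 - [target]) while solid is left; crystals form when [target] > cs4 (solubility = 0.0580 M, k = 6.50 × 10⁻⁵ s⁻¹)
    (constants at 25 °C)

Part of south-west's hold on its target is how little target dissolves, acting together with the time given: with all target dissolved it ends at 69.1%, and left ten times as long at 66.0%. East, with crystals still at 39.7%, drains 0.00778 M d⁻¹ in its second half, slower than the 0.0150 M d⁻¹ reckoned. South-west makes isomer of the product at 8.47 × 10⁻⁴ M d⁻¹; that drain, carried to the like flask charged at 0.40 M, gives 8.47% of its charge, and that flask holds 8.06%.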